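(Readings and results were generated by integration from invented constants; noise was put on by code.)

Ash receives on average 0.600 equiv of D during its feed. This is the mean delivered charge, counted whether spent or not, and it matches the south run's charge.

| flask | X | D | remark | time |
|---|---|---|---|---|
| east | 0.30 M | 1.2 equiv | run made earlier |  |
| west | 0.15 M | 1.2 equiv | run made earlier |  |
| south-west | 0.60 M | 1.2 equiv | run made earlier |  |
| south | 0.30 M | 0.60 equiv | run made earlier |  |
| ash | 0.30 M | 1.20 equiv (fed, over 3.0 d) | all else is in the flask from the start; the feed brings no volume worth counting | 5.0 d |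
| elm | 0.30 M | 1.20 equiv | everything together at the start | 5.0 d |
| cedar | 0.30 M (fed, over 3.0 d) | 1.20 equiv | all else is in the flask from the start; the feed brings no volume worth counting | 5.0 d |

- east (time / d: Q / %): 0.625: 10.9; 1.25: 25.5; 1.67: 32.3; 2.50: 43.2; 3.00: 46.0
- west (time / d: Q / %): 0.333: 1.4; 0.625: 6.6; 1.04: 12.1; 2.00: 26.6; 4.00: 40.8
- south-west (time / d: Q / %): 0.333: 6.2; 1.04: 30.4; 1.67: 42.9; 3.00: 57.6; 4.00: 61.7
- south (time / d: Q / %): 0.333: 2.2; 1.04: 12.0; 1.67: 18.7; 3.00: 27.2; 4.00: 29.4

(scatter of a reading: 0.5 percentage points)

- the flask with the highest amount of Q, in percent of the X charged ("all alike" if they lie within 1.5 percentage points) (ash / elm / cedar / all alike)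
- final Q, as a percentage of the X charged, in ash
- final Q, as a percentage of the X charged, in elm
- final Q, as a percentage of the X charged, in cedar

- what was read earlier has a scatter of 0.5 percentage points, one standard deviation

The readings give a ladder. Q lags by about 0.158 d in the east run, an induction period read by drawing the early slope back to zero, and this is far shorter than the feed. Next comes the climb of Q. East is still rising at 3.00 d, with 2.8 percentage points gained over its last 0.500 d, so the climb in east is not over when a time equal to the 3.0 d feed has passed. The flasks are read at 5.0 d. During the climb Q follows the D charged: at 1.67 d south holds 0.579 of east's Q on 0.500 of its D. The reckoning here therefore reads ash at the end of its feed from south at 3.00 d, 27.2%. That is less than the 46.0% of east, whose recipe elm repeats, so ash should trail elm.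

The forecast differs. It names ash, with ash at 56%, elm at 49.5% and cedar at 38%, on the ground that “Ash holds D low, so waste should be lower and X stays in excess”.

The flasks give elm as highest: ash 39.2%, elm 55.8%, cedar 52.4%.

    X ⇌ G (K = 2.30, k = 0.0580 /h)
    D → E (k = 0.180 /h)
    G + E → Q (k = 0.130 /M/h)
    2 G → Z (k = 0.110 /M/h)
    D → L (k = 0.0380 /h)

At the end of its feed ash holds 25.9% of Q, close to the 27.2% read from 0.600 equiv. The gap of 17 points between elm and ash falls to 7.5 points in the run without the step from two G to Z, the largest single effect, though not the whole gap. Ash ends with Z at 49.6%, elm at 32.8%.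

The neighbour of ash charged with 0.720 equiv of D has a mean delivered charge of 0.360 equiv, which is 0.600 of ash's 0.600 equiv, so ash's Q scales to 23.5%. The computed flask gives 26.7%.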